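The runs stem from a simulated flask with constants of no real substance; the scatter is artificial.

Budget the incoming ligand before extrapolating any curve.

| setting | larch | ash | flask |
|---|---|---|---|
| starting complex | 0.50 M | 0.75 M | 0.50 M |
| incoming ligand | 1 equiv | 1 equiv | 1.00 equiv |
| protic impurity | 0.10 M | 0.10 M | 0.100 M |
| remark | the very flask that is asked about, followed so far | run made earlier |  |
| time |  |  | 2.5 min |

- larch (time / s: complex with one exchanged / %, side product / %): 10.0: 13.3, 6.9; 20.0: 11.7, 11.2; 40.0: 11.1, 20.1; 50.0: 9.8, 23.8; 80.0: 10.2, 33.9
- ash (time / min: complex with one exchanged / %, side product / %): 0.500: 11.2, 21.3; 1.00: 9.2, 33.7; 1.50: 8.2, 43.1; 2.00: 7.1, 49.0; 2.50: 6.9, 52.7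

(standard deviation of a reading: 0.5 percentage points)

- percent here means starting complex units held: one side product counts as two
- what is said of leaving ligand includes crystals
- crystals is a solid; its amount is given per volume of the solution
- steps thought possible: starting complex + incoming ligand <-> leaving ligand + complex with one exchanged; complex with one exchanged + incoming ligand <-> leaving ligand + complex with two exchanged; complex with two exchanged + incoming ligand <-> leaving ligand + complex with three exchanged; starting complex + complex with one exchanged -> side product; protic impurity + incoming ligand -> quenched reagent; crystals <-> leaving ligand
- the reaction counts as stopped when no species that holds the starting complex changes by six tenths of a point or more over the second half of the time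

1. why nothing more happens at 2.5 min, or that something still does (all of the starting complex has reacted / forward and back rates have come level / it is still moving)
2. complex with one exchanged at 2.5 min, in percent of the starting complex charged
3. side product at 2.5 min, in percent of the starting complex charged

Let the protic impurity quench its full share, and keep what remains per starting complex charged: 0.800, the exchange budget of the incoming ligand, the limiting reagent. A side product unit holds 0.5 ligand, complex with one exchanged holds 1, and the unread complex with two exchanged holds 2. Neglect free ligand and complex with three exchanged, and the two balances give: starting complex = 1 − 0.5·budget − 0.750·side product − 0.5·complex with one exchanged. In larch that reads 0.372 at 50.0 s and 0.295 at 80.0 s. Take the side product rate as proportional to starting complex times complex with one exchanged; the last larch interval reads, within its scatter, a coefficient of 0.101 s⁻¹.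

Integrate larch to 2.5 min. Holding complex with one exchanged at its last larch reading, 10.2%, gives an estimated top, 50.3%. Holding it at 6.9%, which ash read at 52.7% of side product, higher than that top, gives an estimated bottom, 46.6%. That bottom stands 13 percentage points above the reading at 80.0 s, a reading already inside the second half of the time, so call larch still moving.

The forecast, reckoned by scaling ash and summing rates, gives it is still moving, 8% and 47.5%, inside the bracket, and reads in ash “doubly exchanged complex building up late”. The flask gives it is still moving, 7.61% and 47.3%, also inside.

    starting complex + incoming ligand ⇌ leaving ligand + complex with one exchanged (K = 0.860, k = 3.80 M⁻¹ s⁻¹)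
    complex with one exchanged + incoming ligand ⇌ leaving ligand + complex with two exchanged (K = 6.06, k = 9.92 M⁻¹ s⁻¹)
    complex with two exchanged + incoming ligand ⇌ leaving ligand + complex with three exchanged (K = 0.414, k = 1.67 M⁻¹ s⁻¹)
    starting complex + complex with one exchanged → side product (k = 0.0853 M⁻¹ s⁻¹)
    protic impurity + incoming ligand → quenched reagent (k = 6.84 M⁻¹ s⁻¹)
    crystals ⇌ leaving ligand, rate k6*(cs6 - [leaving ligand]) while solid is left; crystals form when [leaving ligand] > cs6 (solubility = 25.0 mM, k = 1.72 s⁻¹)

Spend the same budget on the neighbouring flask with 0.40 M of protic impurity: its charge gives 0.200. There 5.17% of the impurity still stands at 2.50 min, and the 0.379 M of quenched reagent leaves 0.241 so far. Its side product, 40.9%, holds 0.204 of that, against 0.236 of 0.800 in the asked flask. In the neighbour, 56% of the starting complex remains, and incoming ligand is down to 0.176% of its charge.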